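The numbers in the tables stem from a simulated flask for substances that don't exist, noise included.

Turn the question round: ask what elm and ash would need in order to end level. They share a recipe and differ in time, so a tie needs the excess to stand at nearly the same height at the two stopping times.

| setting | Sunday's | Friday's | elm | ash |
|---|---|---|---|---|
| left-handed substrate | 0.50 M | 0.50 M | 0.50 M | 0.50 M |
| right-handed substrate | 0.50 M | 0.50 M | 0.50 M | 0.50 M |
| coupling partner | 3.1 equiv | 4.8 equiv | 2.20 equiv | 2.20 equiv |
| catalyst | 4.5 mol% | 4.5 mol% | 4.5 mol% | 4.5 mol% |
| added ligand | 17 mM | 17 mM | 17 mM | 17 mM |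
| remark | run made earlier | run made earlier |  |  |
| time |  |  | 2.5 min | 0.80 min |

| run | time / min | right-handed substrate / % | left-handed substrate / % | left-handed product / % |
|---|---|---|---|---|
| Sunday's | 0.167 | 54 | 47 | 2 |
| Sunday's | 0.500 | 47 | 41 | 8 |
| Sunday's | 0.833 | 49 | 37 | 14 |
| Sunday's | 1.33 | 48 | 31 | 22 |
| Sunday's | 2.00 | 46 | 28 | 27 |
| Sunday's | 2.50 | 42 | 28 | 31 |
| Sunday's | 3.00 | 40 | 25 | 34 |
| Friday's | 0.167 | 49 | 46 | 5 |
| Friday's | 0.500 | 51 | 38 | 15 |
| Friday's | 0.833 | 47 | 32 | 19 |
| Friday's | 1.33 | 47 | 26 | 28 |
| Friday's | 2.00 | 42 | 21 | 40 |
| Friday's | 2.50 | 38 | 19 | 41 |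
| Friday's | 3.00 | 36 | 16 | 48 |

(standard deviation of a reading: 1.5 percentage points)

- catalyst is single-handed; left-handed substrate and right-handed substrate are mirror images of each other, charged as a racemate, each of them at the stated concentration
- the numbers in the tables scatter by 1.5 percentage points (one standard deviation)
- an excess is the difference of the two amounts in percent of their sum
- an excess is below zero if the other one leads

- the flask that ends with the higher excess of right-handed substrate over left-handed substrate among what is left of the two, or "neither" when 2 percentage points or less lies between them (elm / ash / neither)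
- excess of right-handed substrate over left-handed substrate among what is left of the two at the end, elm
- excess of right-handed substrate over left-handed substrate among what is left of the two at the end, ash

In Friday's run the product reached 48 % while the left-handed substrate had lost 34.0 %, which is less than the product, so I let the right-handed substrate S feed the left-handed substrate L with constant k each way. L couples with a pseudo-first-order constant κ. From Friday's run, S lost over the area under S − L gave k = 0.278 min⁻¹. Product over the area under L, scaled by hand to the partner charge of elm and ash, gave κ = 0.266 min⁻¹. For the excess e = (S − L)/(S + L) the pair collapses into one equation: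

de/dt = (κ/2)(1 − e·e) − 2ke

Integrated from zero, it is a lag with a time constant τ, the rise time of the excess 1.62 min, and a plateau e∞:

e∞ = κ/(1/τ + 2k) = 22.7 %

e(t) ≈ e∞(1 − exp(−t/τ))

I dropped a small term, 0.0516, from the exact denominator. Elm reached 17.9 % and ash 8.85 %. Ash stopped at 0.493 of τ, sooner than one time constant, which left a gap of 9 percentage points against the margin of 2 points.

The forecast said elm, with 17 % (14 % to 20.5 %) for elm and 8.4 % (6.5 % to 10.5 %) for ash, and it noted of its coupling constant: “That is an extrapolation from two points.” My elm figure stood higher than its own, as did my ash figure, and I had used Friday's run by itself.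

    coupling partner + catalyst + left-handed substrate → catalyst + left-handed product (k = 0.380 L² mol⁻² s⁻¹)
    coupling partner + catalyst + right-handed substrate → catalyst + right-handed product (k = 0.00220 L² mol⁻² s⁻¹)
    left-handed substrate ⇌ right-handed substrate (k = 0.00430 s⁻¹)
    coupling partner → decomposed reagent (k = 2.20 × 10⁻⁴ s⁻¹)
    catalyst + added ligand ⇌ idle complex, settled at all times (K = 150 L mol⁻¹)

The simulation put elm ahead, with 16.8 % there and 8.97 % in ash. A reading of ash at 20 s is the same flask with the time moved. The lag, with the same τ of 1.62 min and plateau of 22.7 %, gives 4.22 % there, and the simulation stood at 4.35 %.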